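**Assumptions and notation.** (+)-Sclareolide and isofraxidin are bought; the C3-selective P450 BM3 variant of step 1 is a known enzyme expressed in E. coli. Drimane numbering is used: C11 = CH2 on C9, C12 = CH3 on C8, C15 = CH3 on C10, α = face opposite the C10 methyl. The target is (3R,5R,9R,10R): 3α-ester, 5α-H, 9β-H, 10β-CH3. It is therefore the 3-epi, 9-epi relative of the usual drimenol series, and the route inverts both centres.

## Retrosynthetic overview

1. C11–O aryl ether: last step, Mitsunobu union of isofraxidin with the 9-epi hydroxymethyl enone 10.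
2. C9 (9β-H): thiyl-radical hydrogen-atom-transfer (HAT) stereo-editing of the γ-centre of enone acetate 8 (new), then acetate methanolysis.
3. C3 and C6: one Cr(VI) oxidation installs both carbonyls; L-Selectride then acylation sets the axial 3α-isovalerate.
4. Drimane C11–O: MeLi opening and Baeyer–Villiger oxidation excise the lactone carbonyl carbon of 3β-hydroxysclareolide; acid dehydration gives the Δ7 alkene.
5. Rings: none is formed. Both carbocycles and C5/C10 come from (+)-sclareolide, the coumarin from isofraxidin; C3–O comes from enzymatic C–H hydroxylation.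

## Route

Step 1
Reactants: 1 (+)-sclareolide
Product: 2 3β-hydroxysclareolide
Conditions: P450 BM3 variant (C3-selective), NADP+ (cat.), phosphite dehydrogenase, Na2HPO3, air, KPi pH 8, 25 °C
Reagents that add atoms: dioxygen O=O
Why: Known enzymatic C–H hydroxylation (P450 oxygen rebound) that is site-selective for C3 of sclareolide and returns OH with retention on the equatorial β face, giving the (3S) alcohol.

Step 2
Reactants: 2 3β-hydroxysclareolide
Product: 3 3β,8α-dihydroxy-14,15,16-trinorlabdan-12-one
Conditions: MeLi (2.5 equiv), THF, −78 → 0 °C; then H2O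
Reagents that add atoms: methyllithium [Li]C
Why: Organolithium addition to a lactone: the first equivalent deprotonates the 3-OH, the second adds to the lactone carbonyl, and the lithium hemiketal holds until quench, so the methyl ketone forms without touching a stereocentre.

Step 3
Reactants: 3 3β,8α-dihydroxy-14,15,16-trinorlabdan-12-one
Product: 4 3β,8α-dihydroxydriman-11-yl acetate
Conditions: CF3CO3H (from (CF3CO)2O and H2O2·urea), Na2HPO4, CH2Cl2, 0 °C
Reagents that add atoms: trifluoroperacetic acid OOC(=O)C(F)(F)F
Why: Baeyer–Villiger oxidation in which the primary C11 migrates in preference to methyl, so the former lactone carbon ends up as an acetyl group and C11 carries oxygen; the buffer protects the tertiary alcohol.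

Step 4
Reactants: 4 3β,8α-dihydroxydriman-11-yl acetate
Product: 5 3β-hydroxydrim-7-en-11-yl acetate
Conditions: TsOH·H2O (10 mol%), PhMe, 50 °C
Reagents that add atoms: none
Why: Acid-catalysed E1 dehydration of the tertiary C8 alcohol only: the axial 7α-H is lost to give the Δ7 alkene, any exocyclic alkene re-enters the cation, and loss of the hindered C9–H next to CH2OAc is slower; the 3-OH and acetate stay.

Step 5
Reactants: 5 3β-hydroxydrim-7-en-11-yl acetate
Product: 6 3,6-dioxodrim-7-en-11-yl acetate
Conditions: CrO3 (15 equiv), 3,5-dimethylpyrazole (15 equiv), CH2Cl2, −20 °C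
Reagents that add atoms: chromium trioxide O=[Cr](=O)=O
Why: Cr(VI)–pyrazole allylic oxidation (Salmond type) converts the only ring allylic CH2 (C6) into the enone carbonyl and oxidises the 3-OH to the ketone in the same flask, without base, so C5 and C9 are untouched.

Step 6
Reactants: 6 3,6-dioxodrim-7-en-11-yl acetate
Product: 8 3α-(3-methylbutanoyloxy)-6-oxodrim-7-en-11-yl acetate, via lithium 3α-alkoxide 7 (not isolated)
Conditions: L-Selectride (1.1 equiv), THF, −78 °C; then isovaleryl chloride (3 equiv), DMAP (cat.), −78 → 0 °C
Reagents that add atoms: 3-methylbutanoyl chloride CC(C)CC(Cl)=O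
Why: Reductive acylation: the bulky hydride attacks the 4,4-dimethyl-3-ketone from the equatorial direction and gives the axial 3α-alkoxide (3R), the hindered conjugated C6 carbonyl and the acetate are not reduced at −78 °C, and the alkoxide is acylated in place.

Step 7
Reactants: 8 3α-(3-methylbutanoyloxy)-6-oxodrim-7-en-11-yl acetate
Product: 10 11-hydroxy-6-oxo-9βH-drim-7-en-3α-yl 3-methylbutanoate, via 9-epi acetate 9 (not isolated)
Conditions: (4-MeOC6H4S)2 (20 mol%), 390 nm LED, PhH, 25 °C; then K2CO3 (0.3 equiv), MeOH, 0 °C
Reagents that add atoms: none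
Why: Proposed new method: photogenerated arylthiyl radicals (ArS–H about 79 kcal/mol, matched to the axial C9–H that is γ to the enone) abstract the 9α-hydrogen reversibly and ArSH returns hydrogen to the planar dienoyl radical until the mixture drains into the more stable 9β-H epimer 9, whose CH2OAc is pseudo-axial and free of A(1,2) strain with the C8 methyl and whose remaining C9–H is poorly aligned with the enone π system; no anion is formed, so the acetate (a vinylogous β-leaving group) is not expelled, and catalytic carbonate in methanol then transesterifies only the primary acetate; the closest known reaction types are thiyl-radical HAT epimerisation of C–H stereocentres and the base epimerisation of polygodial to its more stable 9-epimer.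

Step 8
Reactants: 10 11-hydroxy-6-oxo-9βH-drim-7-en-3α-yl 3-methylbutanoate; 11 isofraxidin
Product: 12 target ether CNP0279705.1
Conditions: PPh3 (1.5 equiv), DIAD (1.5 equiv), THF, 0 → 23 °C
Reagents that add atoms: none
Why: Mitsunobu etherification: the acidic phenol (pKa about 7.7) displaces the oxyphosphonium by SN2 at the primary C11, which forms the key C–O bond without touching a stereocentre; vinylogous E1cB is avoided because the 9β-H is pseudo-equatorial and poorly aligned with the enone π system.

## Compound list

1 | (+)-sclareolide | O=C1C[C@H]2[C@@](C)(CC[C@H]3C(C)(C)CCC[C@]23C)O1 | starting material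
2 | 3β-hydroxysclareolide | O=C1C[C@H]2[C@@](C)(CC[C@H]3C(C)(C)[C@@H](O)CC[C@]23C)O1 | intermediate
3 | 3β,8α-dihydroxy-14,15,16-trinorlabdan-12-one (11-acetonyl drimane diol; 5α-H, 9α-H) | CC(=O)C[C@H]1[C@](C)(O)CC[C@H]2C(C)(C)[C@@H](O)CC[C@]12C | intermediate
4 | 3β,8α-dihydroxydriman-11-yl acetate | CC(=O)OC[C@H]1[C@](C)(O)CC[C@H]2C(C)(C)[C@@H](O)CC[C@]12C | intermediate
5 | 3β-hydroxydrim-7-en-11-yl acetate (9α-H) | CC(=O)OC[C@H]1C(C)=CC[C@H]2C(C)(C)[C@@H](O)CC[C@]12C | intermediate
6 | 3,6-dioxodrim-7-en-11-yl acetate (9α-H) | CC(=O)OC[C@H]1C(C)=CC(=O)[C@H]2C(C)(C)C(=O)CC[C@]12C | intermediate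
7 | lithium 3α-alkoxide of 3α-hydroxy-6-oxodrim-7-en-11-yl acetate | CC(=O)OC[C@H]1C(C)=CC(=O)[C@H]2C(C)(C)[C@H]([O-])CC[C@]12C.[Li+] | intermediate
8 | 3α-(3-methylbutanoyloxy)-6-oxodrim-7-en-11-yl acetate (9α-H) | CC(=O)OC[C@H]1C(C)=CC(=O)[C@H]2C(C)(C)[C@H](OC(=O)CC(C)C)CC[C@]12C | intermediate
9 | 3α-(3-methylbutanoyloxy)-6-oxo-9βH-drim-7-en-11-yl acetate (9-epi acetate) | CC(=O)OC[C@@H]1C(C)=CC(=O)[C@H]2C(C)(C)[C@H](OC(=O)CC(C)C)CC[C@]12C | intermediate
10 | 11-hydroxy-6-oxo-9βH-drim-7-en-3α-yl 3-methylbutanoate | OC[C@@H]1C(C)=CC(=O)[C@H]2C(C)(C)[C@H](OC(=O)CC(C)C)CC[C@]12C | intermediate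
11 | isofraxidin (7-hydroxy-6,8-dimethoxycoumarin) | COc1cc2ccc(=O)oc2c(OC)c1O | starting material
12 | 6,8-dimethoxy-7-{[3α-(3-methylbutanoyloxy)-6-oxo-9βH-drim-7-en-11-yl]oxy}coumarin, (3R,5R,9R,10R) | COc1cc2ccc(=O)oc2c(OC)c1OC[C@@H]1C(C)=CC(=O)[C@H]2C(C)(C)[C@H](OC(=O)CC(C)C)CC[C@]12C | target

## Step count and risks

Total steps: 8. Longest linear sequence: 8 (1 → 12); isofraxidin enters in the last step.

**Step 4 (regioselective dehydration).** The tertiary cation can also give the exocyclic Δ8(12) or the tetrasubstituted Δ8(9) alkene. Fallback, setting out from 4: dehydrate with Martin sulfurane in CH2Cl2 at −45 °C, where the tertiary alcohol reacts much faster than the hindered 3-OH, to give mainly 3β-hydroxydrim-8(12)-en-11-yl acetate F1. Then move the double bond into the ring with catalytic Co(salen)Cl and PhSiH3 (metal-hydride HAT isomerisation, which removes the accessible C7 hydrogen and not the hindered C9 one). This comes back to the route at 5.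

**Step 6 (chemoselective reduction and acylation in one flask).** The enone carbonyl could be reduced, or the alkoxide could trigger loss of the C11 acetate. Fallback, setting out from 5: oxidise only the alcohol with Dess–Martin periodinane to 3-oxodrim-7-en-11-yl acetate F2. Reduce with L-Selectride to 3α-hydroxydrim-7-en-11-yl acetate F3 and acylate with isovaleryl chloride and pyridine to 3α-(3-methylbutanoyloxy)drim-7-en-11-yl acetate F4. Then run the Cr(VI)–3,5-dimethylpyrazole allylic oxidation, so the C3 centre is set before any enone exists. This costs one extra step and comes back at 8.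

**Step 7 (proposed new HAT stereo-editing).** HAT may be slow, thiyl radicals may add to the enone, and the equilibrium is expected to be only about 5:1 to 10:1 in favour of the 9β-H epimer, so the minor epimer would have to be recycled. Fallback with known chemistry, setting out from 8: treat with K2CO3 (1 equiv) in MeOH at 25–40 °C. Methanolysis of the primary acetate is faster than γ-deprotonation and gives 11-hydroxy-6-oxo-9αH-drim-7-en-3α-yl 3-methylbutanoate F5, whose hydroxymethyl group is not a leaving group. Continued base then equilibrates C9 through the extended dienolate to the more stable epimer (base epimerisation at the γ-carbon of an enone, as for polygodial). This comes back at 10.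

## Further compounds

F1 | step 4 | 3β-hydroxydrim-8(12)-en-11-yl acetate | CC(=O)OC[C@H]1C(=C)CC[C@H]2C(C)(C)[C@@H](O)CC[C@]12C
F2 | step 6 | 3-oxodrim-7-en-11-yl acetate | CC(=O)OC[C@H]1C(C)=CC[C@H]2C(C)(C)C(=O)CC[C@]12C
F3 | step 6 | 3α-hydroxydrim-7-en-11-yl acetate | CC(=O)OC[C@H]1C(C)=CC[C@H]2C(C)(C)[C@H](O)CC[C@]12C
F4 | step 6 | 3α-(3-methylbutanoyloxy)drim-7-en-11-yl acetate | CC(=O)OC[C@H]1C(C)=CC[C@H]2C(C)(C)[C@H](OC(=O)CC(C)C)CC[C@]12C
F5 | step 7 | 11-hydroxy-6-oxo-9αH-drim-7-en-3α-yl 3-methylbutanoate | OC[C@H]1C(C)=CC(=O)[C@H]2C(C)(C)[C@H](OC(=O)CC(C)C)CC[C@]12C
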